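Abbreviations used throughout: TBS = tert‑butyl(dimethyl)silyl; "TBSO‑methyl" = CH2OSi(t‑Bu)Me2. Atom labels C1–C15 follow germacrane numbering (ring C1–C10, C1=C10, C14 on C10, C15 on C4, lactone O on C6, C7–C11(=C13)–C12, ester O on C8).

## The problem

The target is a germacranolide: a ten‑membered carbocycle (C1–C10) fused trans across C6–C7 to an α‑methylene‑γ‑butyrolactone (O–C12(=O)–C11(=C13)). It carries a methacrylate on the C8 oxygen and primary alcohols at C14 and C15. The ring contains one trisubstituted alkene, C1=C10, in which the ring bonds to C2 and C9 are cis; the descriptor is E only because the C14 hydroxymethyl outranks C9. Of the four stereocentres (4S, 6R, 7S, 8R), C6, C7 and C8 are contiguous, and C6 can control C7 reliably if both sit on a rigid five‑membered ring. C4 is insulated from them by the C5 methylene and must be set independently. C8 is an exocyclic carbinol beside C7, whose two ring neighbours are nearly equivalent, so it needs reagent control. The methylene lactone and the methacrylate are Michael acceptors and metathesis partners, and a free C8 hydroxyl can translactonise onto C12 under base; these groups must come late and see only mild reagents. The enabling feature is that C7 is the β‑carbon of the lactone carbonyl C12, flanked by oxygenated C6 and C8, while its α‑carbon C11 bears the exocyclic methylene. Conjugate addition of a C8 acyl‑anion equivalent to a C6‑substituted butenolide, with capture of the enolate at C11 by a one‑carbon electrophile, therefore makes both bonds around the lactone at once.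

## Retrosynthesis

**Endgame, 33 back to 30.** No skeletal bond is cut. The two O–Si bonds are cleaved last (33 from 32), the C11=C13 double bond is traced to a C13 acetate that leaves by E1cB elimination (32 from 31), and the C8 ester C–O bond is made on the free alcohol (31 from 30). Unveiling the methylene lactone earlier would expose it to metathesis, where C13 could pair with the C10 methylene to close a cyclopentene, and to a free C8 hydroxyl that can add to it. The methacrylate must follow ring closure, because with the C10 methylene it would close a six‑membered unsaturated lactone instead. The acetate both distinguishes the C13 oxygen from the C8 oxygen and serves as the leaving group. The forward steps need only amine‑base acylation, brief amidine base and buffered fluoride.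

**Ring closure, 30 back to 29.** The C1=C10 double bond is cut. It is the only ring bond that can be formed from two groups (a vinyl and a 1,1‑disubstituted alkene) that are inert to all the carbanion chemistry before it. Closure at C5–C6 or C7–C8 would instead put carbonyl or organometallic handles into the fragments and make the three‑component union intramolecular. Precursor 29 is a single five‑membered ring with two chains on adjacent, trans‑disposed carbons. The forward metathesis must close a ten‑membered ring and deliver the ring‑cis trisubstituted alkene, which is the less strained isomer.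

**C8 carbinol, 29 back to 26.** The C8–H bond is cut to ketone 28, the C8=O to the dithiane of 27, and the C13 acetate to the alcohol of 26. Reduction before ring closure is preferred to reduction in the ring. In 28 the carbonyl has clearly different flanks (branched C7 against the C9 methylene), which is what an oxazaborolidine catalyst discriminates, whereas in the macrocycle the facial bias would be conformational and unknown. Also, 28 is a β,γ‑unsaturated, β‑acyloxy ketone that should be consumed at once, not carried through a hot metathesis.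

**Key disconnection, 26 to 22 + 15 + 23.** The C7–C8 and C11–C13 bonds are cut together. This uses the innate polarity of the butenolide (electrophilic C7, nucleophilic C11 after addition). The neighbouring cut C6–C7 would require a C7 nucleophile β to a carbonyl, which has no simple equivalent. The precursors are a mono‑substituted butenolide 15 carrying C1–C6 with C4 and C6 set, an achiral dithiane 22 carrying C8–C10 and C14, and formaldehyde 23. The forward reaction must add 1,4 and not 1,2, must not deprotonate C6, and must approach C7 anti to the C6 side chain.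

**Butenolide, 15 back to 10 + 11.** The lactone C12–O bond and the cis alkene are traced to the γ‑hydroxy ynoate 13, and the C6–C7 bond is cut to aldehyde 10 and ethyl propiolate 11. This brings C7, C11 and C12 in one piece at the correct oxidation level. A chiral‑pool butenolide would instead need a C4–C5 bond formed next to a base‑sensitive lactone. Because C4 is 1,3 to C6 and exerts little bias, the alkynylation must be catalyst‑controlled, and the semihydrogenation must spare the terminal alkene.

**C4 stereocentre, 10 back to 1 + 2 + 5.** The C4–C5 bond is cut in an auxiliary‑controlled enolate alkylation (7 from 4 and tert‑butyl bromoacetate 5). The carboxyl carbon of hex‑5‑enoic acid 1 becomes C15, and the bromoacetate delivers C5–C6 as an ester that is distinguishable from the terminal alkene; an allyl electrophile would give two equivalent alkenes. Reduction, silylation and partial reduction (8, 9, 10) then adjust oxidation levels. The auxiliary 2 must be the (R)‑benzyl oxazolidinone to give the 4S centre.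

**Dithiane, 22 back to 20 + 16.** The C8–C9 bond is cut to 1,3‑dithiane 20 and allylic bromide 19, which comes from the symmetrical diol 16 through mono‑silyl ether 18. The symmetry of the 2‑methylidenepropane unit makes SN2 and SN2′ alkylation give the same product.

## Roads not taken

**Alternative 1:** The cut is C6–C7 together with the C11=C13 double bond, both made by a [2,3]‑Wittig–Still shift. Tin–lithium exchange at C6 of the thirteen‑membered α‑stannyl allylic ether A1 would give an α‑alkoxy carbanion that attacks C7, breaks the C13–O bond and contracts the ring to the ten‑membered carbocycle A2, with the exocyclic methylene already in place.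
- Merits: the strained ring is reached by contraction of an easier macrocycle, not by direct closure. The C1=C10 geometry can be fixed in an open chain, and no hydroxymethyl detour is needed for C13. On ring formation this road is at least as good as the chosen one.
- Weak points: A1 needs a configurationally defined stannane carbon and a defined C7=C11 geometry inside a large ring. Their transfer to the C6/C7 pair through a macrocyclic transition state is hard to predict, and a [1,2]‑shift competes. A2 still has C12 as a PMB ether, so PMB removal, two oxidations and lactonisation precede the ester and silyl manipulations, with three classes of protecting group in play.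
- Comparison: the chosen plan sets against it the predictable C6‑to‑C7 relay on a butenolide, a lactone at the right oxidation level from the start, and far shorter access to the key substrate.

**Alternative 2:** The cut is C5–C6 plus the lactone C6–O bond. CrCl2 (divalent chromium) would convert the allylic bromide of the acyclic aldehyde ester A3 into an allylchromium that adds to the C6 aldehyde, closing the ten‑membered ring; the chromium alkoxide would then lactonise onto the C12 ester to give A4.
- Merits: both rings close in one mild, chemoselective operation, and the C1=C10 alkene is installed with defined geometry beforehand. In ring‑forming economy this is better than the chosen plan, which needs a separate metathesis.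
- Weak points: A4 has no C4 stereocentre (C4 is an exocyclic methylene) and no C13. C4 would have to be created late by hydroboration on a flexible ring that also holds the C1=C10 alkene, with uncertain facial selectivity, and the lactone would still need α‑methylenation. The C6 configuration relative to C7 would be set in a macrocyclic addition with no firm model. A3 requires a C7/C8 stereodiad next to an epimerisable aldehyde.
- Comparison: the chosen plan fixes C4 by an auxiliary at the outset, fixes C6/C7 on a rigid ring, and brings C13 in during the key step.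

**Alternative 3:** The cut is C7–C11 (lactone closure) and C11=C13. Deprotonation of the C6 phosphonoacetate A5 would give a carbanion that opens the trans C7–C8 epoxide at C7 and then olefinates formaldehyde, giving the methylene lactone A6 with the C8 hydroxyl free.
- Merits: A6 is two steps from the target (methacrylation, desilylation), the methylene arises without a dehydration, and C7 and C8 follow stereospecifically from the epoxide. The endgame is shorter and cleaner than that of the chosen plan.
- Weak points: all the difficulty moves into A5. This is a ten‑membered carbocycle that must already hold C4, C6 and a trans epoxide of the right absolute configuration, which implies a second, strained ring‑trans alkene and a face‑selective epoxidation. Opening an epoxide with a stabilised phosphonoacetate anion is sluggish, and the backside alignment needed to close a trans‑fused five‑membered ring onto a medium‑ring epoxide is not assured. Base with a free C8 alkoxide next to C12 also invites translactonisation.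
- Comparison: the chosen plan assembles the lactone and its stereocentres convergently from two small fragments before any macrocycle exists, and pays for this with two extra functional‑group steps at the end.

Key step: step 11

Remark on step 6: the ProPhenol enantiomer is fixed by the required outcome (alkynyl delivery to the Si face of aldehyde 10, giving the 4R carbinol). (S,S)‑ProPhenol is written on that basis, and its antipode would be used unchanged in all other respects if the facial sense proved opposite.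

## Route

Step 1
Reactants: 1 hex‑5‑enoic acid; 2 (4R)‑4‑benzyl‑1,3‑oxazolidin‑2‑one
Product: 4 (4R)‑4‑benzyl‑3‑(hex‑5‑enoyl)‑1,3‑oxazolidin‑2‑one, via hex‑5‑enoic pivalic anhydride 3 (not isolated)
Conditions: t‑BuCOCl, Et3N, THF, −20 °C; then LiCl, 2, −20 °C to rt
Reagents that add atoms: none
Why: Mixed‑anhydride N‑acylation of an Evans oxazolidinone; the LiCl‑activated oxazolidinone attacks the less hindered carbonyl of anhydride 3; no stereocentre is formed.

Step 2
Reactants: 4 (4R)‑4‑benzyl‑3‑(hex‑5‑enoyl)‑1,3‑oxazolidin‑2‑one; 5 tert‑butyl bromoacetate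
Product: 7 tert‑butyl (3S)‑3‑{[(4R)‑4‑benzyl‑2‑oxo‑1,3‑oxazolidin‑3‑yl]carbonyl}hept‑6‑enoate, via sodium Z‑enolate 6 (not isolated)
Conditions: NaN(SiMe3)2, THF, −78 °C; then 5, −78 to −40 °C
Reagents that add atoms: none
Why: Evans asymmetric alkylation; the chelated sodium Z‑enolate 6 is alkylated by the reactive α‑bromo ester on the face opposite the benzyl group, which with the (R)‑auxiliary gives the S centre that becomes C4.

Step 3
Reactants: 7 tert‑butyl (3S)‑3‑{[(4R)‑4‑benzyl‑2‑oxo‑1,3‑oxazolidin‑3‑yl]carbonyl}hept‑6‑enoate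
Product: 8 tert‑butyl (3S)‑3‑(hydroxymethyl)hept‑6‑enoate
Conditions: LiBH4, MeOH (1 equiv), THF, 0 °C
Reagents that add atoms: none
Why: Reductive removal of the auxiliary; LiBH4 attacks the activated imide carbonyl faster than the hindered tert‑butyl ester, and a cold, short reaction with neutral work‑up should prevent lactonisation; C4 is untouched.

Step 4
Reactants: 8 tert‑butyl (3S)‑3‑(hydroxymethyl)hept‑6‑enoate
Product: 9 tert‑butyl (3S)‑3‑(TBSO‑methyl)hept‑6‑enoate
Conditions: TBSCl, imidazole, CH2Cl2, 0 °C to rt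
Reagents that add atoms: tert‑butyl(chloro)dimethylsilane, CC(C)(C)[Si](C)(C)Cl
Why: Standard silylation of a primary alcohol; the C15 oxygen is now masked for the whole route.

Step 5
Reactants: 9 tert‑butyl (3S)‑3‑(TBSO‑methyl)hept‑6‑enoate
Product: 10 (3S)‑3‑(TBSO‑methyl)hept‑6‑enal
Conditions: i‑Bu2AlH, CH2Cl2, −78 °C; aq. potassium sodium tartrate work‑up
Reagents that add atoms: none
Why: Partial reduction of an ester to the aldehyde through a tetrahedral aluminium hemiacetal that is stable at −78 °C; the stereocentre is β to the carbonyl and cannot epimerise.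

Step 6
Reactants: 10 (3S)‑3‑(TBSO‑methyl)hept‑6‑enal; 11 ethyl propiolate
Product: 13 ethyl (4R,6S)‑4‑hydroxy‑6‑(TBSO‑methyl)dec‑9‑en‑2‑ynoate, via methylzinc alkynylide 12 (not isolated)
Conditions: Me2Zn, (S,S)‑ProPhenol ligand (2,6‑bis{[(S)‑2‑(hydroxydiphenylmethyl)pyrrolidin‑1‑yl]methyl}‑4‑methylphenol, cat.), Ph3P=O (cat.), 11, toluene, 0 °C; then 10, 0 to 4 °C
Reagents that add atoms: none
Why: Catalytic enantioselective alkynylation of an aldehyde by a dinuclear zinc–ProPhenol catalyst; alkynylide 12 is delivered to the Si face under catalyst control, since the 1,3‑remote C4 centre exerts little bias, and this sets C6 (4R in this compound).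

Step 7
Reactants: 13 ethyl (4R,6S)‑4‑hydroxy‑6‑(TBSO‑methyl)dec‑9‑en‑2‑ynoate
Product: 15 (5R)‑5‑[(2S)‑2‑(TBSO‑methyl)hex‑5‑en‑1‑yl]furan‑2(5H)‑one, via Z‑hydroxy enoate 14 (not isolated)
Conditions: H2 (1 atm, 1 equiv uptake), Pd/CaCO3 poisoned with Pb(OAc)2 (Lindlar catalyst), quinoline, EtOAc, rt; filter; pyridinium p‑toluenesulfonate (cat.), toluene, 50 °C
Reagents that add atoms: none
Why: Lindlar semihydrogenation reduces the conjugated alkyne cis in preference to the terminal alkene, and the Z‑γ‑hydroxy enoate 14 lactonises under mild acid to the butenolide; no bond to C6 is broken, so its configuration is kept.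

Step 8
Reactants: 16 2‑methylidenepropane‑1,3‑diol
Product: 18 2‑(TBSO‑methyl)prop‑2‑en‑1‑ol, via monosodium alkoxide 17 (not isolated)
Conditions: NaH (1.0 equiv), THF, 0 °C to rt; then TBSCl
Reagents that add atoms: tert‑butyl(chloro)dimethylsilane, CC(C)(C)[Si](C)(C)Cl
Why: Monosilylation of a symmetrical diol through its sparingly soluble monosodium alkoxide, a standard way to desymmetrise such diols.

Step 9
Reactants: 18 2‑(TBSO‑methyl)prop‑2‑en‑1‑ol
Product: 19 {[2‑(bromomethyl)prop‑2‑en‑1‑yl]oxy}(tert‑butyl)dimethylsilane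
Conditions: CBr4, PPh3, CH2Cl2, 0 °C
Reagents that add atoms: tetrabromomethane, BrC(Br)(Br)Br
Why: Appel bromination of an allylic alcohol under neutral conditions that leave the silyl ether intact.

Step 10
Reactants: 20 1,3‑dithiane; 19 {[2‑(bromomethyl)prop‑2‑en‑1‑yl]oxy}(tert‑butyl)dimethylsilane
Product: 22 2‑[2‑(TBSO‑methyl)prop‑2‑en‑1‑yl]‑1,3‑dithiane, via 2‑lithio‑1,3‑dithiane 21 (not isolated)
Conditions: n‑BuLi, THF, −30 °C; then 19, −78 to 0 °C
Reagents that add atoms: none
Why: Corey–Seebach alkylation; lithiodithiane 21 displaces the allylic bromide, and SN2 and SN2′ attack give the same constitution because the allyl unit is symmetrical.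

Step 11
Reactants: 22 2‑[2‑(TBSO‑methyl)prop‑2‑en‑1‑yl]‑1,3‑dithiane; 15 (5R)‑5‑[(2S)‑2‑(TBSO‑methyl)hex‑5‑en‑1‑yl]furan‑2(5H)‑one; 23 formaldehyde
Product: 26 (3R,4S,5R)‑3‑(hydroxymethyl)‑5‑[(2S)‑2‑(TBSO‑methyl)hex‑5‑en‑1‑yl]‑4‑{2‑[2‑(TBSO‑methyl)prop‑2‑en‑1‑yl]‑1,3‑dithian‑2‑yl}oxolan‑2‑one, via lithiated dithiane 24 (not isolated), via lithium lactone enolate 25 (not isolated)
Conditions: 22, n‑BuLi, THF, −30 °C, 2 h; DMPU, −78 °C; 15 in THF, −78 °C; then anhydrous monomeric CH2O (THF solution from cracked paraformaldehyde, excess), −78 °C; aq. NH4Cl at −78 °C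
Reagents that add atoms: none
Why: Deprotonation of 22 at the dithiane carbon gives the C8 acyl‑anion equivalent 24, which adds in Michael fashion to C7 of butenolide 15 to form the C7–C8 bond, and the resulting lithium enolate 25 undergoes aldol addition at C11 to formaldehyde to form the C11–C13 bond. The closest known reaction type is the tandem conjugate addition of 2‑lithio‑1,3‑dithianes to butenolides with aldehyde trapping of the lactone enolate. No ring is closed. C7 is set by C6: the nucleophile approaches the flat five‑membered ring anti to the C6 side chain, giving the 6,7‑trans lactone. C11 is set by C7: formaldehyde approaches the enolate anti to the bulky dithianyl group, giving the 7,11‑trans product, and this centre is erased later. The step needs 1,4‑ over 1,2‑addition and over deprotonation at C6; the soft sulfur‑stabilised anion, the solvent‑separated ion pair formed with DMPU and the low temperature should secure this. Excess monomeric formaldehyde should outrun proton transfer to the enolate, and the cold quench should prevent retro‑aldol loss of C13.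

Step 12
Reactants: 26 (3R,4S,5R)‑3‑(hydroxymethyl)‑5‑[(2S)‑2‑(TBSO‑methyl)hex‑5‑en‑1‑yl]‑4‑{2‑[2‑(TBSO‑methyl)prop‑2‑en‑1‑yl]‑1,3‑dithian‑2‑yl}oxolan‑2‑one
Product: 27 [(3R,4S,5R)‑2‑oxo‑5‑[(2S)‑2‑(TBSO‑methyl)hex‑5‑en‑1‑yl]‑4‑{2‑[2‑(TBSO‑methyl)prop‑2‑en‑1‑yl]‑1,3‑dithian‑2‑yl}oxolan‑3‑yl]methyl acetate
Conditions: Ac2O, pyridine, DMAP (cat.), CH2Cl2, 0 °C
Reagents that add atoms: acetic anhydride, CC(=O)OC(C)=O
Why: Acetylation of a primary alcohol; the acetate keeps the C13 oxygen distinct from the later C8 hydroxyl, holds C11 as sp3 through metathesis, and is the leaving group of step 17.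

Step 13
Reactants: 27 [(3R,4S,5R)‑2‑oxo‑5‑[(2S)‑2‑(TBSO‑methyl)hex‑5‑en‑1‑yl]‑4‑{2‑[2‑(TBSO‑methyl)prop‑2‑en‑1‑yl]‑1,3‑dithian‑2‑yl}oxolan‑3‑yl]methyl acetate
Product: 28 [(3R,4S,5R)‑2‑oxo‑4‑[3‑(TBSO‑methyl)but‑3‑enoyl]‑5‑[(2S)‑2‑(TBSO‑methyl)hex‑5‑en‑1‑yl]oxolan‑3‑yl]methyl acetate
Conditions: MeI, CaCO3, MeCN–H2O (9:1), 40 °C; product used directly
Reagents that add atoms: water, O
Why: Alkylative dithiane hydrolysis (S‑methylation, then hydrolysis of the sulfonium) under CaCO3 buffer, which tolerates alkenes, silyl ethers and the acetate; the near‑neutral medium should spare the β,γ‑unsaturated, β‑acyloxy ketone, which is taken on at once.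

Step 14
Reactants: 28 [(3R,4S,5R)‑2‑oxo‑4‑[3‑(TBSO‑methyl)but‑3‑enoyl]‑5‑[(2S)‑2‑(TBSO‑methyl)hex‑5‑en‑1‑yl]oxolan‑3‑yl]methyl acetate
Product: 29 [(3R,4R,5R)‑4‑[(1R)‑1‑hydroxy‑3‑(TBSO‑methyl)but‑3‑en‑1‑yl]‑2‑oxo‑5‑[(2S)‑2‑(TBSO‑methyl)hex‑5‑en‑1‑yl]oxolan‑3‑yl]methyl acetate
Conditions: (S)‑2‑methyl‑CBS‑oxazaborolidine, catecholborane, toluene, −78 °C; pH 7 buffer work‑up
Reagents that add atoms: none
Why: Corey–Bakshi–Shibata reduction; the (S)‑catalyst treats the branched C7 side as the large group and the C9 methylene as the small one and delivers hydride to give the 8R carbinol under reagent control, while catecholborane at −78 °C leaves lactone, acetate and alkenes alone. (The ring‑carbon descriptor changes from 4S to 4R only because of CIP priorities.)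

Step 15
Reactants: 29 [(3R,4R,5R)‑4‑[(1R)‑1‑hydroxy‑3‑(TBSO‑methyl)but‑3‑en‑1‑yl]‑2‑oxo‑5‑[(2S)‑2‑(TBSO‑methyl)hex‑5‑en‑1‑yl]oxolan‑3‑yl]methyl acetate
Product: 30 [(3R,3aR,4R,6E,10S,11aR)‑4‑hydroxy‑2‑oxo‑6,10‑bis(TBSO‑methyl)‑2,3,3a,4,5,8,9,10,11,11a‑decahydrocyclodeca[b]furan‑3‑yl]methyl acetate
Conditions: second‑generation Grubbs catalyst (H2IMes)(PCy3)Cl2Ru=CHPh (cat.), 1,4‑benzoquinone (cat.), toluene (ca. 1 mM, slow addition of 29), 80 °C
Reagents that add atoms: none
Why: Ring‑closing metathesis between the C1 vinyl group and the C10 1,1‑disubstituted alkene, driven by loss of ethene; the trans lactone holds both chains on adjacent carbons, and the ring‑cis trisubstituted alkene (E by CIP) is expected because the ring‑trans isomer is markedly more strained in a ten‑membered ring.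

Step 16
Reactants: 30 [(3R,3aR,4R,6E,10S,11aR)‑4‑hydroxy‑2‑oxo‑6,10‑bis(TBSO‑methyl)‑2,3,3a,4,5,8,9,10,11,11a‑decahydrocyclodeca[b]furan‑3‑yl]methyl acetate
Product: 31 (3R,3aS,4R,6E,10S,11aR)‑3‑(acetoxymethyl)‑2‑oxo‑6,10‑bis(TBSO‑methyl)‑2,3,3a,4,5,8,9,10,11,11a‑decahydrocyclodeca[b]furan‑4‑yl 2‑methylprop‑2‑enoate
Conditions: methacrylic anhydride, Et3N, DMAP (cat.), CH2Cl2, 0 °C to rt
Reagents that add atoms: methacrylic anhydride, CC(=C)C(=O)OC(=O)C(C)=C
Why: DMAP‑catalysed acylation of the secondary C8 alcohol without alkoxide formation, so translactonisation onto C12 should not compete; C8 keeps its configuration because only the O–H bond reacts.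

Step 17
Reactants: 31 (3R,3aS,4R,6E,10S,11aR)‑3‑(acetoxymethyl)‑2‑oxo‑6,10‑bis(TBSO‑methyl)‑2,3,3a,4,5,8,9,10,11,11a‑decahydrocyclodeca[b]furan‑4‑yl 2‑methylprop‑2‑enoate
Product: 32 (3aS,4R,6E,10S,11aR)‑3‑methylidene‑2‑oxo‑6,10‑bis(TBSO‑methyl)‑2,3,3a,4,5,8,9,10,11,11a‑decahydrocyclodeca[b]furan‑4‑yl 2‑methylprop‑2‑enoate
Conditions: DBU, toluene, 0 °C
Reagents that add atoms: none
Why: E1cB elimination of acetate through the lactone enolate, the usual route from α‑(acyloxymethyl) lactones to α‑methylene lactones; the C11 centre is removed, and brief cold exposure should avoid migration of the new alkene into the ring.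

Step 18
Reactants: 32 (3aS,4R,6E,10S,11aR)‑3‑methylidene‑2‑oxo‑6,10‑bis(TBSO‑methyl)‑2,3,3a,4,5,8,9,10,11,11a‑decahydrocyclodeca[b]furan‑4‑yl 2‑methylprop‑2‑enoate
Product: 33 (3aS,4R,6E,10S,11aR)‑6,10‑bis(hydroxymethyl)‑3‑methylidene‑2‑oxo‑2,3,3a,4,5,8,9,10,11,11a‑decahydrocyclodeca[b]furan‑4‑yl 2‑methylprop‑2‑enoate (CNP0546547.2)
Conditions: HF·pyridine, pyridine, THF, 0 °C to rt
Reagents that add atoms: none
Why: Fluoride desilylation of two primary silyl ethers under buffered, weakly acidic conditions that do not add to the methylene lactone or the methacrylate and do not promote acyl migration.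

## Compound list

1 | hex‑5‑enoic acid | C=CCCCC(=O)O | starting material
2 | (4R)‑4‑benzyl‑1,3‑oxazolidin‑2‑one | O=C1N[C@H](Cc2ccccc2)CO1 | starting material
3 | hex‑5‑enoic pivalic anhydride | C=CCCCC(=O)OC(=O)C(C)(C)C | intermediate
4 | (4R)‑4‑benzyl‑3‑(hex‑5‑enoyl)‑1,3‑oxazolidin‑2‑one | C=CCCCC(=O)N1[C@H](Cc2ccccc2)COC1=O | intermediate
5 | tert‑butyl bromoacetate | CC(C)(C)OC(=O)CBr | starting material
6 | sodium (1Z)‑1‑[(4R)‑4‑benzyl‑2‑oxo‑1,3‑oxazolidin‑3‑yl]hexa‑1,5‑dien‑1‑olate | C=CCC/C=C(\[O-])N1[C@H](Cc2ccccc2)COC1=O.[Na+] | intermediate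
7 | tert‑butyl (3S)‑3‑{[(4R)‑4‑benzyl‑2‑oxo‑1,3‑oxazolidin‑3‑yl]carbonyl}hept‑6‑enoate | C=CCC[C@@H](CC(=O)OC(C)(C)C)C(=O)N1[C@H](Cc2ccccc2)COC1=O | intermediate
8 | tert‑butyl (3S)‑3‑(hydroxymethyl)hept‑6‑enoate | C=CCC[C@@H](CC(=O)OC(C)(C)C)CO | intermediate
9 | tert‑butyl (3S)‑3‑(TBSO‑methyl)hept‑6‑enoate | C=CCC[C@@H](CC(=O)OC(C)(C)C)CO[Si](C)(C)C(C)(C)C | intermediate
10 | (3S)‑3‑(TBSO‑methyl)hept‑6‑enal | C=CCC[C@@H](CC=O)CO[Si](C)(C)C(C)(C)C | intermediate
11 | ethyl propiolate | C#CC(=O)OCC | starting material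
12 | ethyl 3‑(methylzincio)prop‑2‑ynoate | C[Zn]C#CC(=O)OCC | intermediate
13 | ethyl (4R,6S)‑4‑hydroxy‑6‑(TBSO‑methyl)dec‑9‑en‑2‑ynoate | C=CCC[C@@H](C[C@@H](O)C#CC(=O)OCC)CO[Si](C)(C)C(C)(C)C | intermediate
14 | ethyl (2Z,4R,6S)‑4‑hydroxy‑6‑(TBSO‑methyl)deca‑2,9‑dienoate | C=CCC[C@@H](C[C@@H](O)/C=C\C(=O)OCC)CO[Si](C)(C)C(C)(C)C | intermediate
15 | (5R)‑5‑[(2S)‑2‑(TBSO‑methyl)hex‑5‑en‑1‑yl]furan‑2(5H)‑one | O=C1C=C[C@@H](C[C@@H](CO[Si](C)(C)C(C)(C)C)CCC=C)O1 | intermediate
16 | 2‑methylidenepropane‑1,3‑diol | C=C(CO)CO | starting material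
17 | sodium 2‑(hydroxymethyl)prop‑2‑en‑1‑olate | C=C(CO)C[O-].[Na+] | intermediate
18 | 2‑(TBSO‑methyl)prop‑2‑en‑1‑ol | C=C(CO)CO[Si](C)(C)C(C)(C)C | intermediate
19 | {[2‑(bromomethyl)prop‑2‑en‑1‑yl]oxy}(tert‑butyl)dimethylsilane | C=C(CBr)CO[Si](C)(C)C(C)(C)C | intermediate
20 | 1,3‑dithiane | C1CSCSC1 | starting material
21 | 2‑lithio‑1,3‑dithiane | [Li]C1SCCCS1 | intermediate
22 | 2‑[2‑(TBSO‑methyl)prop‑2‑en‑1‑yl]‑1,3‑dithiane | C=C(CO[Si](C)(C)C(C)(C)C)CC1SCCCS1 | intermediate
23 | formaldehyde | C=O | starting material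
24 | 2‑lithio‑2‑[2‑(TBSO‑methyl)prop‑2‑en‑1‑yl]‑1,3‑dithiane | [Li]C1(CC(=C)CO[Si](C)(C)C(C)(C)C)SCCCS1 | intermediate
25 | lithium (4S,5R)‑5‑[(2S)‑2‑(TBSO‑methyl)hex‑5‑en‑1‑yl]‑4‑{2‑[2‑(TBSO‑methyl)prop‑2‑en‑1‑yl]‑1,3‑dithian‑2‑yl}‑4,5‑dihydrofuran‑2‑olate | C=C(CO[Si](C)(C)C(C)(C)C)CC1(SCCCS1)[C@H]2C=C(O[Li])O[C@@H]2C[C@@H](CO[Si](C)(C)C(C)(C)C)CCC=C | intermediate
26 | (3R,4S,5R)‑3‑(hydroxymethyl)‑5‑[(2S)‑2‑(TBSO‑methyl)hex‑5‑en‑1‑yl]‑4‑{2‑[2‑(TBSO‑methyl)prop‑2‑en‑1‑yl]‑1,3‑dithian‑2‑yl}oxolan‑2‑one | C=C(CO[Si](C)(C)C(C)(C)C)CC1(SCCCS1)[C@H]2[C@H](CO)C(=O)O[C@@H]2C[C@@H](CO[Si](C)(C)C(C)(C)C)CCC=C | intermediate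
27 | [(3R,4S,5R)‑2‑oxo‑5‑[(2S)‑2‑(TBSO‑methyl)hex‑5‑en‑1‑yl]‑4‑{2‑[2‑(TBSO‑methyl)prop‑2‑en‑1‑yl]‑1,3‑dithian‑2‑yl}oxolan‑3‑yl]methyl acetate | C=C(CO[Si](C)(C)C(C)(C)C)CC1(SCCCS1)[C@H]2[C@H](COC(C)=O)C(=O)O[C@@H]2C[C@@H](CO[Si](C)(C)C(C)(C)C)CCC=C | intermediate
28 | [(3R,4S,5R)‑2‑oxo‑4‑[3‑(TBSO‑methyl)but‑3‑enoyl]‑5‑[(2S)‑2‑(TBSO‑methyl)hex‑5‑en‑1‑yl]oxolan‑3‑yl]methyl acetate | C=C(CO[Si](C)(C)C(C)(C)C)CC(=O)[C@H]1[C@H](COC(C)=O)C(=O)O[C@@H]1C[C@@H](CO[Si](C)(C)C(C)(C)C)CCC=C | intermediate
29 | [(3R,4R,5R)‑4‑[(1R)‑1‑hydroxy‑3‑(TBSO‑methyl)but‑3‑en‑1‑yl]‑2‑oxo‑5‑[(2S)‑2‑(TBSO‑methyl)hex‑5‑en‑1‑yl]oxolan‑3‑yl]methyl acetate | C=C(CO[Si](C)(C)C(C)(C)C)C[C@@H](O)[C@H]1[C@H](COC(C)=O)C(=O)O[C@@H]1C[C@@H](CO[Si](C)(C)C(C)(C)C)CCC=C | intermediate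
30 | [(3R,3aR,4R,6E,10S,11aR)‑4‑hydroxy‑2‑oxo‑6,10‑bis(TBSO‑methyl)‑2,3,3a,4,5,8,9,10,11,11a‑decahydrocyclodeca[b]furan‑3‑yl]methyl acetate | O[C@@H]1C/C(CO[Si](C)(C)C(C)(C)C)=C\CC[C@H](CO[Si](C)(C)C(C)(C)C)C[C@H]2OC(=O)[C@@H](COC(C)=O)[C@H]12 | intermediate
31 | (3R,3aS,4R,6E,10S,11aR)‑3‑(acetoxymethyl)‑2‑oxo‑6,10‑bis(TBSO‑methyl)‑2,3,3a,4,5,8,9,10,11,11a‑decahydrocyclodeca[b]furan‑4‑yl 2‑methylprop‑2‑enoate | C=C(C)C(=O)O[C@@H]1C/C(CO[Si](C)(C)C(C)(C)C)=C\CC[C@H](CO[Si](C)(C)C(C)(C)C)C[C@H]2OC(=O)[C@@H](COC(C)=O)[C@H]12 | intermediate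
32 | (3aS,4R,6E,10S,11aR)‑3‑methylidene‑2‑oxo‑6,10‑bis(TBSO‑methyl)‑2,3,3a,4,5,8,9,10,11,11a‑decahydrocyclodeca[b]furan‑4‑yl 2‑methylprop‑2‑enoate | C=C(C)C(=O)O[C@@H]1C/C(CO[Si](C)(C)C(C)(C)C)=C\CC[C@H](CO[Si](C)(C)C(C)(C)C)C[C@H]2OC(=O)C(=C)[C@H]12 | intermediate
33 | (3aS,4R,6E,10S,11aR)‑6,10‑bis(hydroxymethyl)‑3‑methylidene‑2‑oxo‑2,3,3a,4,5,8,9,10,11,11a‑decahydrocyclodeca[b]furan‑4‑yl 2‑methylprop‑2‑enoate | C=C(C)C(=O)O[C@@H]1C/C(CO)=C\CC[C@H](CO)C[C@H]2OC(=O)C(=C)[C@H]12 | target

## Step count and least certain steps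

Total steps: 18. Longest linear sequence: 15 (steps 1–7, then 11–18); the dithiane branch (steps 8–10) is 3 steps.

**Step 11 (key step).**
- Risk: the basic 2‑alkyl dithiane anion may deprotonate C6 of the butenolide (dienolate formation, with loss of material and of C6 integrity) or add to the lactone carbonyl. Trapping may also be incomplete if proton transfer to the enolate outruns the aldol with formaldehyde.
- Fallback: change the acyl‑anion equivalent to a softer, less basic one. Lithiated bis(phenylsulfanyl)methane is alkylated with bromide 19 to give tert‑butyl({2‑[2,2‑bis(phenylsulfanyl)ethyl]prop‑2‑en‑1‑yl}oxy)dimethylsilane F1. Its anion (n‑BuLi, THF, −78 °C) is of a class that adds 1,4 to butenolides. Coupling with 15 and 23 as before should give the bis(phenylsulfanyl) analogue F2 of the hydroxymethyl lactone. Acetylation gives F3, and hydrolysis of the dithioketal (MeI, CaCO3, aq. MeCN) rejoins the route at ketone 28.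

**Step 15 (ring closure).**
- Risk: intermolecular metathesis through the C1 vinyl group may outrun closure of the strained ring, or some ring‑trans alkene may form.
- Fallback: close the ring on ketone 28, where C8 is trigonal and the transannular demands differ, to give the macrocyclic keto lactone F4. Reduce F4 with the same (S)‑oxazaborolidine and catecholborane, returning to the route at 30.

**Step 14 (C8 carbinol).**
- Risk: poor facial selectivity if the catalyst preference opposes the intrinsic bias of the C7 centre, and base‑ or acid‑triggered conjugation of the C10 alkene before reduction is complete.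
- Fallback: accept the 8S epimer F5 (separated, or made deliberately with the (R)‑catalyst if the substrate bias dominates). Ring‑close it as in step 15 to the 8‑epi macrocycle F6, then esterify with inversion by a Mitsunobu reaction (methacrylic acid, PPh3, diisopropyl azodicarboxylate), which delivers 31 directly.

**Step 13 (dithiane hydrolysis).**
- Risk: slow hydrolysis of the hindered dithiane gives time for migration of the C10 alkene into conjugation with the new ketone, or for β‑elimination of the C6 carboxylate.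
- Fallback: ring‑close first. Metathesis of dithiane 27, where the dithiane acts as a gem‑disubstituent that favours closure, gives the spiro‑dithiane macrocycle F7. Hydrolysis then gives F4, in which a conjugated trisubstituted enone would be strained inside the ten‑membered ring, and reduction returns to 30.

**Step 6 (alkynylation).**
- Risk: low diastereoselectivity and self‑aldol condensation with an unbranched, enolisable aldehyde.
- Fallback: add LiC≡CCO2Et (from 11 and LiN(SiMe3)2, THF, −78 °C) to 10 without stereocontrol to give the C4‑epimeric carbinols F8. Oxidise with Dess–Martin periodinane to ynone F9, then reduce with (R)‑Alpine‑borane (from (+)‑α‑pinene), which gives the R propargylic alcohol for alkynyl alkyl ketones, rejoining the route at 13.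

## Further compounds

F1 | step 11 | tert‑butyl({2‑[2,2‑bis(phenylsulfanyl)ethyl]prop‑2‑en‑1‑yl}oxy)dimethylsilane | C=C(CO[Si](C)(C)C(C)(C)C)CC(Sc1ccccc1)Sc1ccccc1
F2 | step 11 | (3R,4S,5R)‑4‑[1,1‑bis(phenylsulfanyl)‑3‑(TBSO‑methyl)but‑3‑en‑1‑yl]‑3‑(hydroxymethyl)‑5‑[(2S)‑2‑(TBSO‑methyl)hex‑5‑en‑1‑yl]oxolan‑2‑one | C=C(CO[Si](C)(C)C(C)(C)C)CC(Sc1ccccc1)(Sc1ccccc1)[C@H]1[C@H](CO)C(=O)O[C@@H]1C[C@@H](CO[Si](C)(C)C(C)(C)C)CCC=C
F3 | step 11 | [(3R,4S,5R)‑4‑[1,1‑bis(phenylsulfanyl)‑3‑(TBSO‑methyl)but‑3‑en‑1‑yl]‑2‑oxo‑5‑[(2S)‑2‑(TBSO‑methyl)hex‑5‑en‑1‑yl]oxolan‑3‑yl]methyl acetate | C=C(CO[Si](C)(C)C(C)(C)C)CC(Sc1ccccc1)(Sc1ccccc1)[C@H]1[C@H](COC(C)=O)C(=O)O[C@@H]1C[C@@H](CO[Si](C)(C)C(C)(C)C)CCC=C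
F4 | step 15 | [(3R,3aS,6E,10S,11aR)‑2,4‑dioxo‑6,10‑bis(TBSO‑methyl)‑2,3,3a,4,5,8,9,10,11,11a‑decahydrocyclodeca[b]furan‑3‑yl]methyl acetate | O=C1C/C(CO[Si](C)(C)C(C)(C)C)=C\CC[C@H](CO[Si](C)(C)C(C)(C)C)C[C@H]2OC(=O)[C@@H](COC(C)=O)[C@H]12
F5 | step 14 | [(3R,4R,5R)‑4‑[(1S)‑1‑hydroxy‑3‑(TBSO‑methyl)but‑3‑en‑1‑yl]‑2‑oxo‑5‑[(2S)‑2‑(TBSO‑methyl)hex‑5‑en‑1‑yl]oxolan‑3‑yl]methyl acetate | C=C(CO[Si](C)(C)C(C)(C)C)C[C@H](O)[C@H]1[C@H](COC(C)=O)C(=O)O[C@@H]1C[C@@H](CO[Si](C)(C)C(C)(C)C)CCC=C
F6 | step 14 | [(3R,3aR,4S,6E,10S,11aR)‑4‑hydroxy‑2‑oxo‑6,10‑bis(TBSO‑methyl)‑2,3,3a,4,5,8,9,10,11,11a‑decahydrocyclodeca[b]furan‑3‑yl]methyl acetate | O[C@H]1C/C(CO[Si](C)(C)C(C)(C)C)=C\CC[C@H](CO[Si](C)(C)C(C)(C)C)C[C@H]2OC(=O)[C@@H](COC(C)=O)[C@H]12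
F7 | step 13 | [(3R,3aS,6E,10S,11aR)‑2‑oxo‑6,10‑bis(TBSO‑methyl)‑3,3a,5,8,9,10,11,11a‑octahydro‑2H‑spiro[cyclodeca[b]furan‑4,2'‑[1,3]dithian]‑3‑yl]methyl acetate | S1CCCSC12C/C(CO[Si](C)(C)C(C)(C)C)=C\CC[C@H](CO[Si](C)(C)C(C)(C)C)C[C@H]3OC(=O)[C@@H](COC(C)=O)[C@H]23
F8 | step 6 | ethyl (6S)‑4‑hydroxy‑6‑(TBSO‑methyl)dec‑9‑en‑2‑ynoate, mixture of C4 epimers | C=CCC[C@@H](CC(O)C#CC(=O)OCC)CO[Si](C)(C)C(C)(C)C
F9 | step 6 | ethyl (6S)‑4‑oxo‑6‑(TBSO‑methyl)dec‑9‑en‑2‑ynoate | C=CCC[C@@H](CC(=O)C#CC(=O)OCC)CO[Si](C)(C)C(C)(C)C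
A1 | alternative 1 | thirteen‑membered α‑(tributylstannyl) allylic ether (O bridging C6 and C13; C6 configuration and C7=C11 geometry left open) | CC[Si](CC)(CC)O[C@@H]1C/C(CO[Si](c2ccccc2)(c2ccccc2)C(C)(C)C)=C\CC[C@H](CO[Si](c2ccccc2)(c2ccccc2)C(C)(C)C)CC([Sn](CCCC)(CCCC)CCCC)OCC(COCc2ccc(OC)cc2)=C1
A2 | alternative 1 | ten‑membered C6 alcohol with C7 2‑propenyl arm (C12 as PMB ether, C8 as triethylsilyl ether) | CC[Si](CC)(CC)O[C@@H]1C/C(CO[Si](c2ccccc2)(c2ccccc2)C(C)(C)C)=C\CC[C@H](CO[Si](c2ccccc2)(c2ccccc2)C(C)(C)C)C[C@@H](O)[C@@H]1C(=C)COCc1ccc(OC)cc1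
A3 | alternative 2 | acyclic C6 aldehyde with C12 methyl ester, C8 PMB ether and 2‑(bromomethyl)allyl terminus | O=C[C@H](CC(=O)OC)[C@H](OCc1ccc(OC)cc1)C/C(CO[Si](C)(C)C(C)(C)C)=C\CCC(=C)CBr
A4 | alternative 2 | ten‑membered trans‑fused lactone with C4 exocyclic methylene and C8 PMB ether | O(Cc1ccc(OC)cc1)[C@@H]1C/C(CO[Si](C)(C)C(C)(C)C)=C\CCC(=C)C[C@H]2OC(=O)C[C@H]12
A5 | alternative 3 | ten‑membered trans‑C7,C8‑epoxide carrying the C6 diethylphosphonoacetate | CCOP(=O)(OCC)CC(=O)O[C@@H]1C[C@@H](CO[Si](C)(C)C(C)(C)C)CC/C=C(CO[Si](C)(C)C(C)(C)C)\C[C@H]2O[C@H]12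
A6 | alternative 3 | α‑methylene lactone with free C8 hydroxyl and silylated C14 and C15 | O[C@@H]1C/C(CO[Si](C)(C)C(C)(C)C)=C\CC[C@H](CO[Si](C)(C)C(C)(C)C)C[C@H]2OC(=O)C(=C)[C@H]12
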